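**Plan**

1. The last bond cut is the ether bond from the ring D phenol oxygen to the ring C carbon lying between the CH2-bearing carbon (the one leading to C8') and the OH-bearing carbon. That carbon is the carboxyl position of a 6-alkylsalicylate, so putting CO back turns the 18-membered ring into a 19-membered aryl salicylate lactone.
2. The lactone is cut at the CH2–CH2 bridge between rings A and D (styrene/styrene ring-closing metathesis, then hydrogenation) and at the aryl ester (acylation of 3-vinylphenol).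
3. The C7'–C8' bond comes from a laterally lithiated 6-methylsalicylate and a ring A–O–ring B Weinreb amide; the A–O–B ether comes from SNAr of a gallate-derived phenol on ethyl 4-fluorobenzoate.
4. Forward order: ring A, then A–O–B, then ring C (ketone), then a temporary dihydroisocoumarin ring, which is opened and silylated; ring D is added as the ester, the 19-membered ring closes by metathesis, CO loss gives the 18-membered ring, and deprotection follows.
5. The only stereocentre, C7' (S), is set by asymmetric transfer hydrogenation of the aryl ketone and carried first as the lactone oxygen, then as a silyl ether.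

Key step: step 14

Remarks: ring A is the trioxygenated ring, B the para-phenylene, C the ring with OH next to the ether carbon, D the meta-phenylene; C7' is the carbinol carbon and C8' the adjacent CH2. Ethyl 6-methylsalicylate and 3-vinylphenol are taken as purchasable. The (S) sense of step 9 is assigned by analogy with acetophenone-type ketones.

**Step 1**
Reactants: 1 methyl gallate
Product: 2 methyl 3,4-bis(benzyloxy)-5-hydroxybenzoate
Conditions: BnBr (2.05 equiv), K2CO3 (2.2 equiv), DMF, rt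
Reagents that add atoms: benzyl bromide, BrCc1ccccc1
Why: Williamson etherification; the 4-OH para to the ester is the most acidic and one of the two equivalent flanking OH groups reacts next, so two equivalents of benzyl bromide should give mainly the 3,4-dibenzyl ether with one OH left free.

**Step 2**
Reactants: 2 methyl 3,4-bis(benzyloxy)-5-hydroxybenzoate
Product: 3 [3,4-bis(benzyloxy)-5-hydroxyphenyl]methanol
Conditions: LiAlH4, THF, 0 °C to rt
Reagents that add atoms: none
Why: Hydride reduction of the ester with LiAlH4; the benzyl ethers are inert and the phenol is only deprotonated.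

**Step 3**
Reactants: 3 [3,4-bis(benzyloxy)-5-hydroxyphenyl]methanol
Product: 4 3,4-bis(benzyloxy)-5-hydroxybenzaldehyde
Conditions: activated MnO2 (excess), CH2Cl2, rt
Reagents that add atoms: none
Why: Manganese dioxide oxidation is selective for the benzylic alcohol and should leave the phenol and benzyl ethers untouched.

**Step 4**
Reactants: 4 3,4-bis(benzyloxy)-5-hydroxybenzaldehyde; 5 ethyl 4-fluorobenzoate
Product: 6 ethyl 4-[2,3-bis(benzyloxy)-5-formylphenoxy]benzoate
Conditions: K2CO3, dry DMSO, 120 °C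
Reagents that add atoms: none
Why: SNAr diaryl ether synthesis; the para ester activates the fluoride, the phenoxide is meta to the aldehyde and keeps its nucleophilicity, and the aldehyde has no enolisable hydrogen.

**Step 5**
Reactants: 6 ethyl 4-[2,3-bis(benzyloxy)-5-formylphenoxy]benzoate
Product: 7 ethyl 4-[2,3-bis(benzyloxy)-5-ethenylphenoxy]benzoate
Conditions: Ph3PCH3Br, NaHMDS, THF, 0 °C to rt
Reagents that add atoms: methyltriphenylphosphonium bromide, C[P+](c1ccccc1)(c1ccccc1)c1ccccc1.[Br-]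
Why: Wittig methylenation; the non-stabilised ylide attacks the aldehyde far faster than the aryl ester.

**Step 6**
Reactants: 7 ethyl 4-[2,3-bis(benzyloxy)-5-ethenylphenoxy]benzoate
Product: 8 4-[2,3-bis(benzyloxy)-5-ethenylphenoxy]-N-methoxy-N-methylbenzamide
Conditions: MeNH(OMe)·HCl (1.5 equiv), iPrMgCl (3 equiv), THF, −15 to 0 °C
Reagents that add atoms: N,O-dimethylhydroxylamine hydrochloride, CNOC.Cl
Why: Direct ester-to-Weinreb-amide aminolysis by the chloromagnesium amide; the styrene and benzyl ethers are inert to it.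

**Step 7**
Reactants: 9 ethyl 6-methylsalicylate
Product: 10 ethyl 2-(benzyloxy)-6-methylbenzoate
Conditions: BnBr, K2CO3, DMF, 60 °C
Reagents that add atoms: benzyl bromide, BrCc1ccccc1
Why: Williamson etherification of the hydrogen-bonded salicylate OH, which needs only mild heating.

**Step 8**
Reactants: 10 ethyl 2-(benzyloxy)-6-methylbenzoate; 8 4-[2,3-bis(benzyloxy)-5-ethenylphenoxy]-N-methoxy-N-methylbenzamide
Product: 11 ethyl 2-(benzyloxy)-6-(2-{4-[2,3-bis(benzyloxy)-5-ethenylphenoxy]phenyl}-2-oxoethyl)benzoate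
Conditions: 10 (1.2 equiv), LDA (1.2 equiv), THF, −78 °C; then 8; AcOH quench at −78 °C
Reagents that add atoms: none
Why: Lateral (benzylic) lithiation of the o-toluate and acylation by the Weinreb amide, whose chelated tetrahedral adduct should hold until the quench and so prevent double addition and proton transfer to the carbanion.

**Step 9**
Reactants: 11 ethyl 2-(benzyloxy)-6-(2-{4-[2,3-bis(benzyloxy)-5-ethenylphenoxy]phenyl}-2-oxoethyl)benzoate
Product: 13 (3S)-8-(benzyloxy)-3-{4-[2,3-bis(benzyloxy)-5-ethenylphenoxy]phenyl}-3,4-dihydro-1H-isochromen-1-one, via hydroxy ester 12 (not isolated)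
Conditions: RuCl(p-cymene)[(S,S)-TsDPEN] (2 mol%), HCO2H/Et3N (5:2), DMF, 40 °C; then CSA (cat.), CH2Cl2, rt
Reagents that add atoms: none
Why: Noyori–Ikariya asymmetric transfer hydrogenation, in which the (S,S)-ligand should deliver hydride to the Re face of the aryl ketone through the CH/π-stabilised transition state and set C7' as S, followed by closure of the hydroxy ester to the six-membered lactone; the styrene is not reduced by this catalyst.

**Step 10**
Reactants: 13 (3S)-8-(benzyloxy)-3-{4-[2,3-bis(benzyloxy)-5-ethenylphenoxy]phenyl}-3,4-dihydro-1H-isochromen-1-one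
Product: 16 2-(benzyloxy)-6-[(2S)-2-{4-[2,3-bis(benzyloxy)-5-ethenylphenoxy]phenyl}-2-[(tert-butyldimethylsilyl)oxy]ethyl]benzoic acid, via lithium carboxylate 14 (not isolated), via bis-silyl compound 15 (not isolated)
Conditions: LiOH, THF/MeOH/H2O, rt, evaporate and dry; TBSCl, imidazole, DMF, rt; then K2CO3, MeOH/THF/H2O, rt; AcOH to pH 5
Reagents that add atoms: lithium hydroxide, [Li+].[OH-]; tert-butyldimethylsilyl chloride, CC(C)(C)[Si](C)(C)Cl
Why: Saponification of the lactone by acyl–oxygen cleavage (stereocentre untouched), persilylation of the salt kept basic so that it cannot relactonise, and selective methanolysis of the labile silyl ester, a standard lactone-to-silyloxy-acid sequence.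

**Step 11**
Reactants: 16 2-(benzyloxy)-6-[(2S)-2-{4-[2,3-bis(benzyloxy)-5-ethenylphenoxy]phenyl}-2-[(tert-butyldimethylsilyl)oxy]ethyl]benzoic acid; 17 3-ethenylphenol
Product: 19 3-ethenylphenyl 2-(benzyloxy)-6-[(2S)-2-{4-[2,3-bis(benzyloxy)-5-ethenylphenoxy]phenyl}-2-[(tert-butyldimethylsilyl)oxy]ethyl]benzoate, via acid chloride 18 (not isolated)
Conditions: 1-chloro-N,N,2-trimethylprop-1-en-1-amine, CH2Cl2, 0 °C to rt; then 17, Et3N, DMAP (cat.), CH2Cl2, rt
Reagents that add atoms: none
Why: Neutral acid chloride formation with the α-chloroenamine followed by DMAP-catalysed acylation of the phenol, the dependable way to esterify a di-ortho-substituted benzoic acid when the partner is used intermolecularly and in excess.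

**Step 12**
Reactants: 19 3-ethenylphenyl 2-(benzyloxy)-6-[(2S)-2-{4-[2,3-bis(benzyloxy)-5-ethenylphenoxy]phenyl}-2-[(tert-butyldimethylsilyl)oxy]ethyl]benzoate
Product: 20 19-membered stilbene macrolactone (E/Z mixture at the ring A–CH=CH–ring D bridge; S at C7')
Conditions: second-generation Ru–NHC benzylidene metathesis catalyst (10 mol%), CH2Cl2 (1 mM), 40 °C, Ar sparge
Reagents that add atoms: none
Why: Ring-closing metathesis of two styrenes to a stilbene with loss of ethene; high dilution favours the 19-membered ring, and the ester, silyl ether and benzyl ethers do not bind ruthenium.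

**Step 13**
Reactants: 20 19-membered stilbene macrolactone
Product: 21 19-membered macrolactone (ring C aroyl ester of the ring D phenol, saturated CH2–CH2 bridge, three benzyl ethers, (S)-silyl ether)
Conditions: H2 (1 atm), 10% Pd/C, Ph2S (cat.), EtOAc, rt
Reagents that add atoms: none
Why: Catalytic hydrogenation over sulfide-poisoned Pd/C, which reduces the alkene but should not hydrogenolyse aryl benzyl ethers or the aryl ester.

**Step 14**
Reactants: 21 19-membered macrolactone
Product: 22 fully protected 18-membered macrocycle (ring D oxygen bonded directly to ring C; three benzyl ethers; (S)-silyl ether)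
Conditions: Ni(cod)2 (30 mol%), 3,4-bis(dicyclohexylphosphino)thiophene (60 mol%), K3PO4 (1.5 equiv), m-xylene, 150 °C, slow Ar stream
Reagents that add atoms: none
Why: Proposed new method: Ni(0) with the bulky diphosphine should insert into the C(acyl)–O bond of the aryl ester, the aroyl–nickel aryloxide should lose CO by aryl migration, and C–O reductive elimination from the aryl–nickel aryloxide should give the diaryl ether while CO is swept out at 150 °C. The closest known reaction type is the Ni- or Pd-catalysed intermolecular decarbonylative etherification of simple aryl (het)aroates; a macrocyclic, di-ortho-substituted benzoate has not been used. The 18-membered ring closes by ring contraction, the carbonyl carbon being excised from the 19-membered lactone while both ends stay on one nickel centre, so no end-to-end cyclisation and no high dilution are involved. No stereocentre is formed and the C7' silyl ether takes no part. The step needs insertion into the acyl–O bond and not into the aryl–O bonds of the benzyl ethers, the diaryl ether or the ester; the twisted aroyl group has weakened acyl–O conjugation, the ortho benzyloxy oxygen can guide nickel to the carbonyl, and no reductant or nucleophile is present to engage aryl ether bonds.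

**Step 15**
Reactants: 22 fully protected 18-membered macrocycle
Product: 23 (S)-C7' tert-butyldimethylsilyl ether of the target (three free phenols)
Conditions: H2 (1 atm), 10% Pd/C, EtOAc/THF, rt
Reagents that add atoms: none
Why: Hydrogenolysis of the three aryl benzyl ethers in a neutral aprotic medium; the benzylic C7'–O bond is shielded as its silyl ether and diaryl ethers are inert.

**Step 16**
Reactants: 23 (S)-C7' tert-butyldimethylsilyl ether of the target
Product: 24 CNP0356934.1, the (S)-alcohol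
Conditions: HF·pyridine, pyridine, THF, 0 °C to rt
Reagents that add atoms: none
Why: Fluoride-mediated desilylation in a buffered, slightly acidic medium, which avoids phenoxide formation at the catechol and ionisation of the benzylic alcohol.

**Compound list**

1 | methyl gallate | COC(=O)c1cc(O)c(O)c(O)c1 | starting material
2 | methyl 3,4-bis(benzyloxy)-5-hydroxybenzoate | COC(=O)c1cc(O)c(OCc2ccccc2)c(OCc2ccccc2)c1 | intermediate
3 | [3,4-bis(benzyloxy)-5-hydroxyphenyl]methanol | OCc1cc(O)c(OCc2ccccc2)c(OCc2ccccc2)c1 | intermediate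
4 | 3,4-bis(benzyloxy)-5-hydroxybenzaldehyde | O=Cc1cc(O)c(OCc2ccccc2)c(OCc2ccccc2)c1 | intermediate
5 | ethyl 4-fluorobenzoate | CCOC(=O)c1ccc(F)cc1 | starting material
6 | ethyl 4-[2,3-bis(benzyloxy)-5-formylphenoxy]benzoate | CCOC(=O)c1ccc(cc1)Oc1cc(C=O)cc(OCc2ccccc2)c1OCc1ccccc1 | intermediate
7 | ethyl 4-[2,3-bis(benzyloxy)-5-ethenylphenoxy]benzoate | CCOC(=O)c1ccc(cc1)Oc1cc(C=C)cc(OCc2ccccc2)c1OCc1ccccc1 | intermediate
8 | 4-[2,3-bis(benzyloxy)-5-ethenylphenoxy]-N-methoxy-N-methylbenzamide | CON(C)C(=O)c1ccc(cc1)Oc1cc(C=C)cc(OCc2ccccc2)c1OCc1ccccc1 | intermediate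
9 | ethyl 6-methylsalicylate (ethyl 2-hydroxy-6-methylbenzoate) | CCOC(=O)c1c(C)cccc1O | starting material
10 | ethyl 2-(benzyloxy)-6-methylbenzoate | CCOC(=O)c1c(C)cccc1OCc1ccccc1 | intermediate
11 | ethyl 2-(benzyloxy)-6-(2-{4-[2,3-bis(benzyloxy)-5-ethenylphenoxy]phenyl}-2-oxoethyl)benzoate | CCOC(=O)c1c(OCc2ccccc2)cccc1CC(=O)c1ccc(cc1)Oc1cc(C=C)cc(OCc2ccccc2)c1OCc1ccccc1 | intermediate
12 | ethyl 2-(benzyloxy)-6-[(2S)-2-{4-[2,3-bis(benzyloxy)-5-ethenylphenoxy]phenyl}-2-hydroxyethyl]benzoate | CCOC(=O)c1c(OCc2ccccc2)cccc1C[C@H](O)c1ccc(cc1)Oc1cc(C=C)cc(OCc2ccccc2)c1OCc1ccccc1 | intermediate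
13 | (3S)-8-(benzyloxy)-3-{4-[2,3-bis(benzyloxy)-5-ethenylphenoxy]phenyl}-3,4-dihydro-1H-isochromen-1-one | O=C1O[C@H](c2ccc(cc2)Oc2cc(C=C)cc(OCc3ccccc3)c2OCc2ccccc2)Cc2cccc(OCc3ccccc3)c12 | intermediate
14 | lithium 2-(benzyloxy)-6-[(2S)-2-{4-[2,3-bis(benzyloxy)-5-ethenylphenoxy]phenyl}-2-hydroxyethyl]benzoate | [Li+].[O-]C(=O)c1c(OCc2ccccc2)cccc1C[C@H](O)c1ccc(cc1)Oc1cc(C=C)cc(OCc2ccccc2)c1OCc1ccccc1 | intermediate
15 | tert-butyldimethylsilyl 2-(benzyloxy)-6-[(2S)-2-{4-[2,3-bis(benzyloxy)-5-ethenylphenoxy]phenyl}-2-[(tert-butyldimethylsilyl)oxy]ethyl]benzoate | CC(C)(C)[Si](C)(C)OC(=O)c1c(OCc2ccccc2)cccc1C[C@H](O[Si](C)(C)C(C)(C)C)c1ccc(cc1)Oc1cc(C=C)cc(OCc2ccccc2)c1OCc1ccccc1 | intermediate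
16 | 2-(benzyloxy)-6-[(2S)-2-{4-[2,3-bis(benzyloxy)-5-ethenylphenoxy]phenyl}-2-[(tert-butyldimethylsilyl)oxy]ethyl]benzoic acid | OC(=O)c1c(OCc2ccccc2)cccc1C[C@H](O[Si](C)(C)C(C)(C)C)c1ccc(cc1)Oc1cc(C=C)cc(OCc2ccccc2)c1OCc1ccccc1 | intermediate
17 | 3-ethenylphenol (3-vinylphenol) | C=Cc1cccc(O)c1 | starting material
18 | 2-(benzyloxy)-6-[(2S)-2-{4-[2,3-bis(benzyloxy)-5-ethenylphenoxy]phenyl}-2-[(tert-butyldimethylsilyl)oxy]ethyl]benzoyl chloride | ClC(=O)c1c(OCc2ccccc2)cccc1C[C@H](O[Si](C)(C)C(C)(C)C)c1ccc(cc1)Oc1cc(C=C)cc(OCc2ccccc2)c1OCc1ccccc1 | intermediate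
19 | 3-ethenylphenyl 2-(benzyloxy)-6-[(2S)-2-{4-[2,3-bis(benzyloxy)-5-ethenylphenoxy]phenyl}-2-[(tert-butyldimethylsilyl)oxy]ethyl]benzoate | C=Cc1cccc(c1)OC(=O)c1c(OCc2ccccc2)cccc1C[C@H](O[Si](C)(C)C(C)(C)C)c1ccc(cc1)Oc1cc(C=C)cc(OCc2ccccc2)c1OCc1ccccc1 | intermediate
20 | 19-membered stilbene macrolactone, (S), E/Z mixture | c1ccccc1COc1cc2cc(c1OCc1ccccc1)Oc1ccc(cc1)[C@@H](O[Si](C)(C)C(C)(C)C)Cc1cccc(OCc3ccccc3)c1C(=O)Oc1cccc(c1)C=C2 | intermediate
21 | 19-membered macrolactone (ring C aroyl ester of the ring D phenol), (S)-silyl ether | c1ccccc1COc1cc2cc(c1OCc1ccccc1)Oc1ccc(cc1)[C@@H](O[Si](C)(C)C(C)(C)C)Cc1cccc(OCc3ccccc3)c1C(=O)Oc1cccc(c1)CC2 | intermediate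
22 | fully protected 18-membered macrocycle, (S) | c1ccccc1COc1cc2cc(c1OCc1ccccc1)Oc1ccc(cc1)[C@@H](O[Si](C)(C)C(C)(C)C)Cc1cccc(OCc3ccccc3)c1Oc1cccc(c1)CC2 | intermediate
23 | (S)-C7' tert-butyldimethylsilyl ether of the target | Oc1cc2cc(c1O)Oc1ccc(cc1)[C@@H](O[Si](C)(C)C(C)(C)C)Cc1cccc(O)c1Oc1cccc(c1)CC2 | intermediate
24 | CNP0356934.1, (S) | Oc1cc2cc(c1O)Oc1ccc(cc1)[C@@H](O)Cc1cccc(O)c1Oc1cccc(c1)CC2 | target

**Step count and risks**

Total: 16 steps. Longest linear sequence: 15 steps (methyl gallate to the target; step 7 is the only side branch).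

Steps most likely to fail:

Step 14. Nickel may fail to insert into the crowded acyl–O bond, the acyl nickel species may stall before CO loss or be poisoned by CO, or the aryl group may be protonated instead of coupled. The fallback uses known reactions, sets out from 16 through its acid chloride 18 and returns at 22. Reduction of 18 with LiAlH(OtBu)3 (THF, −78 °C) should give 2-(benzyloxy)-6-[(2S)-2-{4-[2,3-bis(benzyloxy)-5-ethenylphenoxy]phenyl}-2-[(tert-butyldimethylsilyl)oxy]ethyl]benzaldehyde F1. A Heck reaction at the iodide of 1-bromo-3-iodobenzene (Pd(OAc)2, Bu4NCl, Et3N, DMF, 80 °C) should give the (E)-stilbene bromo aldehyde F2, and hydrogenation over Pd/C with Ph2S the bibenzyl bromo aldehyde F3. Dakin-type Baeyer–Villiger oxidation with mCPBA (CH2Cl2, 0 °C) should give the aryl formate F4, which is methanolysed (Et3N, MeOH) to the ring C phenol F5. Intramolecular Ullmann etherification (CuI, N,N-dimethylglycine, Cs2CO3, dioxane, 100 °C, high dilution) would then close the 18-membered ring to 22; the crowded carbon enters as the phenol and the unhindered ring D as the bromide.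

Step 12. Intermolecular cross-metathesis may outrun ring closure, or a strained macrocyclic stilbene may reopen, so that oligomers form. The fallback closes the ring at the ester, sets out from 16 and returns at 21. A Heck reaction of 16 with 3-iodophenol (Pd(OAc)2, P(o-tol)3, Et3N, DMF, 90 °C) should give the (E)-stilbene seco acid F6; hydrogenation over Pd/C with Ph2S should give the saturated seco acid F7; Mukaiyama macrolactonisation (2-chloro-1-methylpyridinium iodide, Et3N, MeCN, reflux, slow addition) would give 21.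

Step 10. The hydroxy carboxylate may relactonise to 13 before the alcohol is silylated, or the silyl ester may not be cleaved selectively. The fallback replaces the transient silyl ester by an isolable allyl ester, sets out from 13 (through lithium salt 14) and returns at 16. Alkylation of 14 with allyl bromide (DMF, rt) should give the allyl hydroxy ester F8; TBSOTf and 2,6-lutidine (CH2Cl2, −78 °C) should give the allyl ester silyl ether F9; Pd(PPh3)4 with morpholine (THF, rt) would release 16.

**Further compounds**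

F1 | step 14 | 2-(benzyloxy)-6-[(2S)-2-{4-[2,3-bis(benzyloxy)-5-ethenylphenoxy]phenyl}-2-[(tert-butyldimethylsilyl)oxy]ethyl]benzaldehyde | O=Cc1c(OCc2ccccc2)cccc1C[C@H](O[Si](C)(C)C(C)(C)C)c1ccc(cc1)Oc1cc(C=C)cc(OCc2ccccc2)c1OCc1ccccc1
F2 | step 14 | 2-(benzyloxy)-6-[(2S)-2-(4-{2,3-bis(benzyloxy)-5-[(E)-2-(3-bromophenyl)ethenyl]phenoxy}phenyl)-2-[(tert-butyldimethylsilyl)oxy]ethyl]benzaldehyde | O=Cc1c(OCc2ccccc2)cccc1C[C@H](O[Si](C)(C)C(C)(C)C)c1ccc(cc1)Oc1cc(/C=C/c2cccc(Br)c2)cc(OCc2ccccc2)c1OCc1ccccc1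
F3 | step 14 | 2-(benzyloxy)-6-[(2S)-2-(4-{2,3-bis(benzyloxy)-5-[2-(3-bromophenyl)ethyl]phenoxy}phenyl)-2-[(tert-butyldimethylsilyl)oxy]ethyl]benzaldehyde | O=Cc1c(OCc2ccccc2)cccc1C[C@H](O[Si](C)(C)C(C)(C)C)c1ccc(cc1)Oc1cc(CCc2cccc(Br)c2)cc(OCc2ccccc2)c1OCc1ccccc1
F4 | step 14 | 2-(benzyloxy)-6-[(2S)-2-(4-{2,3-bis(benzyloxy)-5-[2-(3-bromophenyl)ethyl]phenoxy}phenyl)-2-[(tert-butyldimethylsilyl)oxy]ethyl]phenyl formate | O=COc1c(OCc2ccccc2)cccc1C[C@H](O[Si](C)(C)C(C)(C)C)c1ccc(cc1)Oc1cc(CCc2cccc(Br)c2)cc(OCc2ccccc2)c1OCc1ccccc1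
F5 | step 14 | 2-(benzyloxy)-6-[(2S)-2-(4-{2,3-bis(benzyloxy)-5-[2-(3-bromophenyl)ethyl]phenoxy}phenyl)-2-[(tert-butyldimethylsilyl)oxy]ethyl]phenol | Oc1c(OCc2ccccc2)cccc1C[C@H](O[Si](C)(C)C(C)(C)C)c1ccc(cc1)Oc1cc(CCc2cccc(Br)c2)cc(OCc2ccccc2)c1OCc1ccccc1
F6 | step 12 | 2-(benzyloxy)-6-[(2S)-2-(4-{2,3-bis(benzyloxy)-5-[(E)-2-(3-hydroxyphenyl)ethenyl]phenoxy}phenyl)-2-[(tert-butyldimethylsilyl)oxy]ethyl]benzoic acid | OC(=O)c1c(OCc2ccccc2)cccc1C[C@H](O[Si](C)(C)C(C)(C)C)c1ccc(cc1)Oc1cc(/C=C/c2cccc(O)c2)cc(OCc2ccccc2)c1OCc1ccccc1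
F7 | step 12 | 2-(benzyloxy)-6-[(2S)-2-(4-{2,3-bis(benzyloxy)-5-[2-(3-hydroxyphenyl)ethyl]phenoxy}phenyl)-2-[(tert-butyldimethylsilyl)oxy]ethyl]benzoic acid | OC(=O)c1c(OCc2ccccc2)cccc1C[C@H](O[Si](C)(C)C(C)(C)C)c1ccc(cc1)Oc1cc(CCc2cccc(O)c2)cc(OCc2ccccc2)c1OCc1ccccc1
F8 | step 10 | prop-2-en-1-yl 2-(benzyloxy)-6-[(2S)-2-{4-[2,3-bis(benzyloxy)-5-ethenylphenoxy]phenyl}-2-hydroxyethyl]benzoate | C=CCOC(=O)c1c(OCc2ccccc2)cccc1C[C@H](O)c1ccc(cc1)Oc1cc(C=C)cc(OCc2ccccc2)c1OCc1ccccc1
F9 | step 10 | prop-2-en-1-yl 2-(benzyloxy)-6-[(2S)-2-{4-[2,3-bis(benzyloxy)-5-ethenylphenoxy]phenyl}-2-[(tert-butyldimethylsilyl)oxy]ethyl]benzoate | C=CCOC(=O)c1c(OCc2ccccc2)cccc1C[C@H](O[Si](C)(C)C(C)(C)C)c1ccc(cc1)Oc1cc(C=C)cc(OCc2ccccc2)c1OCc1ccccc1
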